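The cycloheptane (C1 carbinol, C2 CHMe, C3 CHOH, C4, C5 ring-fusion CH, C6 lactone O–CH, C7 tiglate O–CH) is read as a cyclopentane C1–C5 into whose C1–C5 bond the dioxygenated C6–C7 unit has been inserted. The C1 carbinol (a former ketone) and the lactone α-carbon on C5 (a former keto group) stand 1,5, the retron of a de Mayo sequence. A [2+2] photocycloaddition of a 2-methoxycyclopentenyl α-keto ester with vinylene carbonate forms C5–C6 and C7–C1 at once; the strained push–pull cyclobutane then opens by retro-aldol cleavage of C1–C5 to the seven-membered ring.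

Key step: step 5

Step 1
Reactants: 1 2-methylcyclopent-2-en-1-one
Product: 3 (2S,3R)-3-hydroxy-2-methylcyclopentan-1-one, via pinacol boronate 2 (not isolated)
Conditions: B2pin2, CuCl (cat.), NaOt-Bu (cat.), Josiphos ligand (enantiomer giving 3R), MeOH, THF, rt; then NaBO3·4H2O, THF/H2O, rt
Reagents that add atoms: bis(pinacolato)diboron CC1(C)OB(OC1(C)C)B1OC(C)(C)C(C)(C)O1; sodium perborate NaBO3 [Na+].[O-]OB=O
Why: Copper-catalysed asymmetric conjugate borylation of the cyclic enone sets C3 under control of the chiral ligand, protonation with equilibration places the C2 methyl group trans, and perborate oxidation of the C–B bond proceeds with retention.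

Step 2
Reactants: 3 (2S,3R)-3-hydroxy-2-methylcyclopentan-1-one
Product: 4 (2S,3R)-3-[(tert-butyldimethylsilyl)oxy]-2-methylcyclopentan-1-one
Conditions: TBSCl, imidazole, DMF, rt
Reagents that add atoms: tert-butyldimethylsilyl chloride CC(C)(C)[Si](C)(C)Cl
Why: Imidazole-promoted silylation of the secondary alcohol is routine and protects the β-hydroxyl against elimination in the enolisation and organometallic steps that follow, without touching a stereocentre.

Step 3
Reactants: 4 silyl ether ketone
Product: 6 (4R,5S)-4-[(tert-butyldimethylsilyl)oxy]-1-methoxy-5-methylcyclopent-1-ene, via dimethyl ketal 5 (not isolated)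
Conditions: HC(OMe)3, MeOH, PPTS (cat.), rt; concentrate; then TMSOTf, i-Pr2NEt, CH2Cl2, −20 °C
Reagents that add atoms: trimethyl orthoformate COC(OC)OC
Why: Acid-catalysed ketalisation followed by silyl-triflate-mediated elimination of methanol from the ketal gives the enol ether, the intermediate oxocarbenium ion losing a proton from the less hindered C5 methylene and not from the C2 methine, so that the C2 and C3 centres are kept.

Step 4
Reactants: 6 methyl enol ether; 7 ethyl chlorooxoacetate
Product: 8 ethyl 2-[(3S,4R)-4-[(tert-butyldimethylsilyl)oxy]-2-methoxy-3-methylcyclopent-1-en-1-yl]-2-oxoacetate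
Conditions: pyridine, CH2Cl2, 0 °C to rt
Reagents that add atoms: none
Why: The nucleophilic C5 of the enol ether is acylated by the oxalyl monochloride and pyridine removes the C5 proton from the oxocarbenium ion, a Friedel–Crafts-type enol ether acylation that gives the conjugated β-methoxy enone with the methoxy group fixed on C1.

Step 5
Reactants: 8 β-methoxy enone keto ester; 9 vinylene carbonate
Product: 10 photoadduct (cis-fused bicyclo[3.2.0]heptane: C1 methoxy; C5 ethoxyoxalyl; C6/C7 cyclic carbonate exo; cyclobutane anti to the C2 methyl group)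
Conditions: hν (Hg lamp, Pyrex, λ > 300 nm), vinylene carbonate (10 equiv), MeCN, −20 °C
Reagents that add atoms: none
Why: Excitation of the β-methoxy enone chromophore of 8 (a vinylogous ester whose C=C lies in the five-membered ring and cannot deactivate by E/Z isomerisation) and intersystem crossing give a triplet that adds to vinylene carbonate through a 1,4-biradical and so forms C5–C6 and C7–C1 in one operation. The closest known reaction type is the de Mayo-type [2+2] photocycloaddition of β-alkoxy enones with alkenes, for which vinylene carbonate is an established partner. The only ring closed is the cyclobutane C1–C5–C6–C7, by stepwise intermolecular [2+2] addition ending in 1,4-biradical recombination (a four-membered closure), and its fusion to the cyclopentane at C1 and C5 is necessarily cis. The alkene should approach the enone face anti to the allylic C2 methyl group, which sets C1, C5 and C6 relative to C2 and C3, and the carbonate ring should take the exo position away from the cyclopentane, which sets C7 and places the C6 oxygen cis to the C5 oxalyl group as step 6 requires. Because the alkene is symmetrical no regiochemical issue arises, so the step needs only facial and exo selectivity, secured by the C2 methyl group next to C1 and by the bulk of the substituted cyclopentane in the biradical closure. C1 and C5 are erased again in step 7 and C7 is inverted in step 14, so the information carried forward is the configuration at C6.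

Step 6
Reactants: 10 photoadduct
Product: 12 cyclobutane-fused α-keto γ-lactone (C6–O in the lactone; C7 hydroxyl free; C1 methoxy), via diol keto ester 11 (not isolated)
Conditions: K2CO3 (0.5 equiv), MeOH, 0 °C
Reagents that add atoms: none
Why: Base-catalysed methanolysis of the cyclic carbonate frees both hydroxyls and the C6 alkoxide, held cis to the C5 oxalyl group on the cyclobutane, closes the five-membered α-keto lactone by transesterification, while the quaternary C5 rules out enolisation and β-elimination.

Step 7
Reactants: 12 cyclobutane-fused α-keto lactone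
Product: 13 cycloheptanone fused to a 3-hydroxybutenolide (C1 ketone; C7 hydroxyl cis to the C6 oxygen)
Conditions: TFA (2 equiv), CH2Cl2/H2O (20:1), 0 °C
Reagents that add atoms: water O
Why: Protonation of the α-keto lactone triggers retro-aldol opening of the strained donor–acceptor cyclobutane at C1–C5 with push from the C1 methoxy group, water converts the methyl oxocarbenium ion into the C1 ketone of the new seven-membered ring, and the α-keto lactone rests as its 3-hydroxybutenolide tautomer, which completes the de Mayo sequence and leaves C6 and C7 untouched.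

Step 8
Reactants: 13 hydroxybutenolide ketone
Product: 14 vinyl triflate of 13
Conditions: PhNTf2, Et3N, CH2Cl2, 0 °C
Reagents that add atoms: N-phenylbis(trifluoromethanesulfonimide) O=S(=O)(N(c1ccccc1)S(=O)(=O)C(F)(F)F)C(F)(F)F
Why: The acidic enol hydroxyl of the 3-hydroxybutenolide is converted chemoselectively into the vinyl triflate by the mild triflimide reagent, the neutral secondary C7 alcohol and the ketone being left alone.

Step 9
Reactants: 14 vinyl triflate
Product: 15 α-methyl butenolide ketone
Conditions: Me4Sn, Pd(PPh3)4 (cat.), LiCl, DMF, 60 °C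
Reagents that add atoms: tetramethylstannane C[Sn](C)(C)C
Why: Stille cross-coupling of the electron-poor vinyl triflate with tetramethylstannane under neutral conditions installs the lactone α-methyl group without epimerising or eliminating the base-sensitive α-hydroxy ketone.

Step 10
Reactants: 15 α-methyl butenolide ketone
Product: 16 cis-fused α-methyl γ-lactone (C1 ketone; C7 hydroxyl)
Conditions: H2 (5 bar), Rh/Al2O3 (5 wt %), EtOAc, rt
Reagents that add atoms: none
Why: Heterogeneous hydrogenation delivers both hydrogens syn to the butenolide face that bears the C6 hydrogen, opposite to the C7 ring branch, so that the cis-fused lactone forms and C5 and the α-methyl centre are set from C6.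

Step 11
Reactants: 16 saturated lactone ketone; 17 methoxyallene
Product: 19 α-hydroxy vinyl ketone (C1 carbinol bearing propenoyl; C1/C7 cis diol), via allenyl ether carbinol 18 (not isolated)
Conditions: 17, n-BuLi, THF, −78 °C; add 16 (2.2 equiv of the lithio reagent), −78 °C; then 5% aq. H2SO4, THF, 0 °C
Reagents that add atoms: water O
Why: 1-Lithio-1-methoxyallene, a small acyl anion equivalent, adds to the C1 ketone from the face opposite to the C2 methyl group, the C7 alkoxide and the lactone, which sets the C1 carbinol with the carbon chain trans to the methyl group, and mild acid hydrolysis of the allenyl enol ether then gives the α-hydroxy vinyl ketone.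

Step 12
Reactants: 19 α-hydroxy vinyl ketone; 20 (Z)-but-2-ene
Product: 21 (E)-but-2-enoyl C1/C7 cis diol
Conditions: Hoveyda–Grubbs second-generation catalyst (5 mol %), (Z)-but-2-ene (excess), CH2Cl2, 40 °C, sealed tube
Reagents that add atoms: none
Why: Olefin cross metathesis of the vinyl ketone with an excess of but-2-ene exchanges the methylene terminus for ethylidene and gives the thermodynamically favoured E enone.

Step 13
Reactants: 21 butenoyl cis diol
Product: 22 C1/C7 cyclic sulfate
Conditions: SO2Cl2, Et3N, CH2Cl2, −78 to 0 °C
Reagents that add atoms: sulfuryl chloride O=S(=O)(Cl)Cl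
Why: The cis C1/C7 diol condenses with sulfuryl chloride to the five-membered cyclic sulfate, which masks the tertiary hydroxyl and activates C7 for substitution without an oxidant that could attack the enone.

Step 14
Reactants: 22 cyclic sulfate; 23 tiglic acid
Product: 26 CNP0183494.2 (target), via cesium sulfate monoester 24 (not isolated), via silyl ether 25 (not isolated)
Conditions: tiglic acid, Cs2CO3, DMF, 50 °C; then 1 M aq. H2SO4, THF, rt
Reagents that add atoms: none
Why: Cesium tiglate opens the cyclic sulfate by SN2 attack at the secondary C7 with inversion, which gives the trans C6/C7 and C1/C7 oxygen pattern, and aqueous acid then hydrolyses the tertiary sulfate monoester and the silyl ether.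

Compound list
1 | 2-methylcyclopent-2-en-1-one | CC1=CCCC1=O | starting material
2 | (2S,3R)-2-methyl-3-(4,4,5,5-tetramethyl-1,3,2-dioxaborolan-2-yl)cyclopentan-1-one | O=C1[C@@H](C)[C@H](B2OC(C)(C)C(C)(C)O2)CC1 | intermediate
3 | (2S,3R)-3-hydroxy-2-methylcyclopentan-1-one (methyl and hydroxyl trans) | O=C1[C@@H](C)[C@H](O)CC1 | intermediate
4 | (2S,3R)-3-[(tert-butyldimethylsilyl)oxy]-2-methylcyclopentan-1-one | O=C1[C@@H](C)[C@H](O[Si](C)(C)C(C)(C)C)CC1 | intermediate
5 | dimethyl ketal of 4 | COC1(OC)[C@@H](C)[C@H](O[Si](C)(C)C(C)(C)C)CC1 | intermediate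
6 | (4R,5S)-4-[(tert-butyldimethylsilyl)oxy]-1-methoxy-5-methylcyclopent-1-ene | COC1=CC[C@@H](O[Si](C)(C)C(C)(C)C)[C@@H]1C | intermediate
7 | ethyl chlorooxoacetate | CCOC(=O)C(=O)Cl | starting material
8 | ethyl 2-[(3S,4R)-4-[(tert-butyldimethylsilyl)oxy]-2-methoxy-3-methylcyclopent-1-en-1-yl]-2-oxoacetate | COC1=C(C(=O)C(=O)OCC)C[C@@H](O[Si](C)(C)C(C)(C)C)[C@@H]1C | intermediate
9 | vinylene carbonate (1,3-dioxol-2-one) | O=C1OC=CO1 | starting material
10 | photoadduct: cis-fused bicyclo[3.2.0]heptane, C1 methoxy, C5 ethoxyoxalyl, exo C6/C7 cyclic carbonate, cyclobutane anti to the C2 methyl and syn to the C3 silyloxy group | CO[C@@]12[C@@H](C)[C@H](O[Si](C)(C)C(C)(C)C)C[C@]1(C(=O)C(=O)OCC)[C@H]1OC(=O)O[C@@H]21 | intermediate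
11 | C6,C7-diol of 10 (carbonate removed, ethyl keto ester intact) | CO[C@@]12[C@@H](C)[C@H](O[Si](C)(C)C(C)(C)C)C[C@]1(C(=O)C(=O)OCC)[C@@H](O)[C@H]2O | intermediate
12 | cyclobutane-fused α-keto γ-lactone (lactone O on C6, free C7 hydroxyl cis to it, C1 methoxy) | CO[C@@]12[C@@H](C)[C@H](O[Si](C)(C)C(C)(C)C)C[C@@]13C(=O)C(=O)O[C@H]3[C@H]2O | intermediate
13 | cycloheptanone fused at C5–C6 to a 3-hydroxybutenolide (C1 ketone, C2 methyl, C3 silyloxy, C7 hydroxyl cis to the C6 oxygen) | O=C1[C@@H](C)[C@H](O[Si](C)(C)C(C)(C)C)CC2=C(O)C(=O)O[C@H]2[C@H]1O | intermediate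
14 | vinyl triflate of 13 | O=C1[C@@H](C)[C@H](O[Si](C)(C)C(C)(C)C)CC2=C(OS(=O)(=O)C(F)(F)F)C(=O)O[C@H]2[C@H]1O | intermediate
15 | α-methyl butenolide analogue of 13 | O=C1[C@@H](C)[C@H](O[Si](C)(C)C(C)(C)C)CC2=C(C)C(=O)O[C@H]2[C@H]1O | intermediate
16 | cis-fused α-methyl γ-lactone (H at C5, C6 and the α-carbon all cis), C1 ketone, C7 hydroxyl cis to the C6 oxygen | O=C1[C@@H](C)[C@H](O[Si](C)(C)C(C)(C)C)C[C@@H]2[C@@H](OC(=O)[C@@H]2C)[C@H]1O | intermediate
17 | methoxyallene (1-methoxypropa-1,2-diene) | COC=C=C | starting material
18 | C1 tertiary carbinol bearing the 1-methoxyallenyl group (hydroxyl cis to the C2 methyl and the C7 hydroxyl) | C=C=C(OC)[C@]1(O)[C@@H](C)[C@H](O[Si](C)(C)C(C)(C)C)C[C@@H]2[C@@H](OC(=O)[C@@H]2C)[C@H]1O | intermediate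
19 | C1 propenoyl carbinol, C1/C7 cis diol | C=CC(=O)[C@]1(O)[C@@H](C)[C@H](O[Si](C)(C)C(C)(C)C)C[C@@H]2[C@@H](OC(=O)[C@@H]2C)[C@H]1O | intermediate
20 | (Z)-but-2-ene | C/C=C\C | starting material
21 | C1 (E)-but-2-enoyl carbinol, C1/C7 cis diol | C/C=C/C(=O)[C@]1(O)[C@@H](C)[C@H](O[Si](C)(C)C(C)(C)C)C[C@@H]2[C@@H](OC(=O)[C@@H]2C)[C@H]1O | intermediate
22 | C1/C7 cyclic sulfate of 21 | C/C=C/C(=O)[C@]1(O3)[C@@H](C)[C@H](O[Si](C)(C)C(C)(C)C)C[C@@H]2[C@@H](OC(=O)[C@@H]2C)[C@H]1OS3(=O)=O | intermediate
23 | tiglic acid ((E)-2-methylbut-2-enoic acid) | C/C=C(\C)C(=O)O | starting material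
24 | cesium C1 sulfate monoester, C7 tiglate (C7 inverted) | C/C=C/C(=O)[C@]1(OS(=O)(=O)[O-])[C@@H](C)[C@H](O[Si](C)(C)C(C)(C)C)C[C@@H]2[C@@H](OC(=O)[C@@H]2C)[C@@H]1OC(=O)/C(C)=C/C.[Cs+] | intermediate
25 | C3 tert-butyldimethylsilyl ether of the target | C/C=C/C(=O)[C@]1(O)[C@@H](C)[C@H](O[Si](C)(C)C(C)(C)C)C[C@@H]2[C@@H](OC(=O)[C@@H]2C)[C@@H]1OC(=O)/C(C)=C/C | intermediate
26 | CNP0183494.2 | C/C=C/C(=O)[C@]1(O)[C@@H](C)[C@H](O)C[C@@H]2[C@@H](OC(=O)[C@@H]2C)[C@@H]1OC(=O)/C(C)=C/C | target

Total step count: 14. Longest linear sequence: 14 steps (1 to 26).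

Steps most likely to fail

Step 5. Capture of the triplet enone by the electron-poor carbonate alkene may be slow, so that hydrogen abstraction or oxetane formation at the 1,2-dicarbonyl unit competes, and face or exo selectivity may be incomplete. The fallback sets out from 8 and changes the partner to the electron-rich 2,2-dimethyl-1,3-dioxole, which should be trapped faster. Irradiation would give the acetonide photoadduct F1. Aqueous acid (80% AcOH, 40 °C) would then remove the acetonide, lactonise the C6 hydroxyl onto the keto ester and trigger the retro-aldol opening in one operation. The route is rejoined at 13, and steps 6 and 7 fall away.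

Step 14. Substitution at C7 may be too slow next to the fully substituted C1, so that elimination or simple hydrolysis back to the cis diol takes over. The fallback sets out from 21 and inverts C7 by an oxidation–reduction pair. Dess–Martin periodinane would oxidise the secondary alcohol to the C7 ketone F2. Me4NBH(OAc)3 in AcOH/MeCN would then deliver hydride from the tertiary C1 hydroxyl, on the face of that hydroxyl, to give the trans diol F3. Acylation of the secondary hydroxyl with tigloyl chloride, Et3N and DMAP would give silyl ether 25, where the route is rejoined; the acid treatment of step 14 then gives 26.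

Step 10. Hydrogenation of the tetrasubstituted alkene may be sluggish, so that reduction of the C1 ketone or attack from the wrong face gains ground. The fallback sets out from 15 and replaces surface hydrogenation by conjugate hydride transfer. Copper hydride made from Cu(OAc)2, 1,2-bis(diphenylphosphino)benzene and tetramethyldisiloxane should add hydride to C5 from the convex face. Protonation of the enolate with t-BuOH at the α-carbon from the same face should lead directly to 16, where the route is rejoined. This fallback makes no new compound (F0).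

Further compounds
F1 | step 5 | acetonide photoadduct (2,2-dimethyl-1,3-dioxolane analogue of 10) | CO[C@@]12[C@@H](C)[C@H](O[Si](C)(C)C(C)(C)C)C[C@]1(C(=O)C(=O)OCC)[C@H]1OC(C)(C)O[C@@H]21
F0 | step 10 | none | none
F2 | step 14 | C7 ketone derived from 21 | C/C=C/C(=O)[C@]1(O)[C@@H](C)[C@H](O[Si](C)(C)C(C)(C)C)C[C@@H]2[C@@H](OC(=O)[C@@H]2C)C1=O
F3 | step 14 | trans diol (C7 epimer of 21) | C/C=C/C(=O)[C@]1(O)[C@@H](C)[C@H](O[Si](C)(C)C(C)(C)C)C[C@@H]2[C@@H](OC(=O)[C@@H]2C)[C@@H]1O
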